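The cyclohexane ring of the tetralin (C1 carries the side chain, C4 the methyl group) is closed last at its CH2–CH2 bond C2–C3, whose two carbons each hang on a benzylic stereocentre (C1, C4) held ortho on the benzene ring. Both centres are first built as allylic benzylic methines bearing an (E)-propenyl group: C4 by an aromatic Claisen rearrangement ortho to the C5 phenol, C1 together with side-chain centre C11 by an Ireland–Claisen rearrangement. Ring-closing metathesis of this ortho-bis(propenylmethine)arene unites the two alkene carbons (like polarity) as C2=C3. One final hydrogenation saturates that bond and removes all four benzyl groups.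

Key step: step 16

Remark on the chemistry: C5/C6 are the phenolic carbons, C7 the carboxyl-bearing carbon, C11 the side-chain methine and C15 the CH(CH3)CH2OH carbon; 5-bromo-2,3-dihydroxybenzoic acid and (R)-3-bromo-2-methylpropan-1-ol are assumed to be catalogue compounds.

Step 1
Reactants: 1 rac-(E)-pent-3-en-2-ol
Product: 2 (2R,3E)-pent-3-en-2-yl acetate
Conditions: vinyl acetate, Novozym 435 (immobilised Candida antarctica lipase B), pentane, rt, stopped near 45% conversion
Reagents that add atoms: vinyl acetate, C=COC(C)=O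
Why: Lipase-catalysed kinetic resolution (Kazlauskas rule) should acylate only the (R)-enantiomer of this methyl carbinol, so the acetate should be essentially enantiopure.

Step 2
Reactants: 2 (2R,3E)-pent-3-en-2-yl acetate
Product: 3 (2R,3E)-pent-3-en-2-ol
Conditions: K2CO3 (cat.), MeOH, rt; distillation
Reagents that add atoms: none
Why: Base-catalysed transesterification cleaves the acyl–oxygen bond only, so the carbinol configuration is retained.

Step 3
Reactants: 4 5-bromo-2,3-dihydroxybenzoic acid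
Product: 5 benzyl 5-bromo-2,3-dihydroxybenzoate
Conditions: BnBr, KHCO3, DMF, 40 °C
Reagents that add atoms: benzyl bromide, BrCc1ccccc1
Why: Hydrogencarbonate deprotonates only the carboxylic acid, so SN2 O-alkylation should give the benzyl ester and leave both phenols free.

Step 4
Reactants: 5 benzyl 5-bromo-2,3-dihydroxybenzoate; 3 (2R,3E)-pent-3-en-2-ol
Product: 6 benzyl 5-bromo-2-hydroxy-3-{[(2S,3E)-pent-3-en-2-yl]oxy}benzoate
Conditions: PPh3, DIAD, THF, 0 °C to rt
Reagents that add atoms: none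
Why: Mitsunobu etherification proceeds with SN2 inversion (R to S) at the allylic carbinol, and the 2-OH, locked in a hydrogen bond to the ester carbonyl, should leave the 3-OH as the reacting phenol.

Step 5
Reactants: 6 benzyl 5-bromo-2-hydroxy-3-{[(2S,3E)-pent-3-en-2-yl]oxy}benzoate
Product: 7 benzyl 5-bromo-2,3-dihydroxy-4-[(2R,3E)-pent-3-en-2-yl]benzoate
Conditions: Eu(fod)3 (10 mol%; fod = 6,6,7,7,8,8,8-heptafluoro-2,2-dimethyloctane-3,5-dionate), CHCl3, 50 °C
Reagents that add atoms: none
Why: Aromatic Claisen rearrangement to the only free ortho position; a chair transition state with the carbinol methyl pseudo-equatorial transfers the (S) ether centre suprafacially to the new (R) benzylic centre (C4 of the target) and leaves an (E)-propenyl group.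

Step 6
Reactants: 7 benzyl 5-bromo-2,3-dihydroxy-4-[(2R,3E)-pent-3-en-2-yl]benzoate
Product: 8 benzyl 2,3-bis(benzyloxy)-5-bromo-4-[(2R,3E)-pent-3-en-2-yl]benzoate
Conditions: BnBr, K2CO3, DMF, 60 °C, under N2
Reagents that add atoms: benzyl bromide, BrCc1ccccc1
Why: Williamson etherification of both phenols gives protecting groups that the final hydrogenolysis removes without touching an acetate.

Step 7
Reactants: 8 benzyl 2,3-bis(benzyloxy)-5-bromo-4-[(2R,3E)-pent-3-en-2-yl]benzoate; 9 but-3-en-2-one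
Product: 10 benzyl 2,3-bis(benzyloxy)-5-[(1E)-3-oxobut-1-en-1-yl]-4-[(2R,3E)-pent-3-en-2-yl]benzoate
Conditions: Pd(OAc)2 (5 mol%), P(o-tol)3 (12 mol%), Et3N, DMF, 100 °C, sealed vessel
Reagents that add atoms: none
Why: Mizoroki–Heck reaction; the electron-poor terminal alkene of 9 should insert far faster than the internal propenyl group, and β-hydride elimination gives the (E)-enone.

Step 8
Reactants: 10 benzyl 2,3-bis(benzyloxy)-5-[(1E)-3-oxobut-1-en-1-yl]-4-[(2R,3E)-pent-3-en-2-yl]benzoate
Product: 11 benzyl 2,3-bis(benzyloxy)-5-[(1E,3R)-3-hydroxybut-1-en-1-yl]-4-[(2R,3E)-pent-3-en-2-yl]benzoate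
Conditions: (S)-2-methyl-CBS-oxazaborolidine (20 mol%), catecholborane, toluene, −78 °C
Reagents that add atoms: none
Why: Corey–Bakshi–Shibata reduction; with the (S)-oxazaborolidine the alkenyl group acts as the large substituent, so 1,2-hydride delivery should give the (R)-allylic alcohol, while catecholborane at −78 °C leaves the benzyl ester and the alkenes alone.

Step 9
Reactants: 12 (2R)-3-bromo-2-methylpropan-1-ol
Product: 13 benzyl (2R)-3-bromo-2-methylpropyl ether
Conditions: benzyl 2,2,2-trichloroacetimidate, TfOH (cat.), CH2Cl2/cyclohexane, 0 °C to rt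
Reagents that add atoms: benzyl 2,2,2-trichloroacetimidate, N=C(OCc1ccccc1)C(Cl)(Cl)Cl
Why: Acid-catalysed imidate benzylation avoids base, which would close the bromo alcohol to an oxetane; the stereocentre is not involved.

Step 10
Reactants: 13 benzyl (2R)-3-bromo-2-methylpropyl ether; 14 ethyl 4-bromobutanoate
Product: 16 ethyl (6S)-7-(benzyloxy)-6-methylheptanoate, via Grignard reagent 15 (not isolated)
Conditions: Mg, THF, 40 °C; then 14, Li2CuCl4 (3 mol%), NMP, THF, 0 °C to rt
Reagents that add atoms: magnesium, [Mg] (held only by intermediate 15)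
Why: Copper-catalysed sp3–sp3 Grignard cross-coupling (Kochi–Cahiez type) is faster than Grignard addition to the ester; the stereocentre is β to the reacting carbon and stays untouched (the descriptor changes by priority only).

Step 11
Reactants: 16 ethyl (6S)-7-(benzyloxy)-6-methylheptanoate
Product: 17 (6S)-7-(benzyloxy)-6-methylheptanoic acid
Conditions: LiOH, THF/MeOH/H2O, rt; then 1 M HCl
Reagents that add atoms: lithium hydroxide, [Li+].[OH-] (supplies the new carboxyl oxygen)
Why: Ordinary saponification; no stereocentre is α to the carboxyl group.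

Step 12
Reactants: 11 benzyl 2,3-bis(benzyloxy)-5-[(1E,3R)-3-hydroxybut-1-en-1-yl]-4-[(2R,3E)-pent-3-en-2-yl]benzoate; 17 (6S)-7-(benzyloxy)-6-methylheptanoic acid
Product: 18 benzyl 2,3-bis(benzyloxy)-5-[(1E,3R)-3-{[(6S)-7-(benzyloxy)-6-methylheptanoyl]oxy}but-1-en-1-yl]-4-[(2R,3E)-pent-3-en-2-yl]benzoate
Conditions: DCC, DMAP (cat.), CH2Cl2, 0 °C to rt
Reagents that add atoms: none
Why: Steglich esterification acylates the alcohol oxygen with retention under neutral conditions, which avoids ionisation of the aryl-conjugated allylic alcohol.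

Step 13
Reactants: 18 benzyl 2,3-bis(benzyloxy)-5-[(1E,3R)-3-{[(6S)-7-(benzyloxy)-6-methylheptanoyl]oxy}but-1-en-1-yl]-4-[(2R,3E)-pent-3-en-2-yl]benzoate
Product: 21 (2S,3S,4E)-2-[(4S)-5-(benzyloxy)-4-methylpentyl]-3-{3,4-bis(benzyloxy)-5-[(benzyloxy)carbonyl]-2-[(2R,3E)-pent-3-en-2-yl]phenyl}hex-4-enoic acid, via silyl ketene acetal 19 (not isolated), via trimethylsilyl ester 20 (not isolated)
Conditions: LDA, THF, −78 °C; TMSCl (premixed with Et3N), −78 °C to rt, then 50 °C; 1 M HCl
Reagents that add atoms: chlorotrimethylsilane, C[Si](C)(C)Cl (held only by intermediates 19 and 20)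
Why: Ireland–Claisen rearrangement: kinetic enolisation in THF puts the alkyl chain cis to the allyloxy oxygen ((E)-silyl ketene acetal 19), and the chair [3,3] shift with the carbinol methyl pseudo-equatorial should transfer the (R) carbinol centre to C1 (S), set C11 (S) anti to the aryl group and leave an (E)-propenyl group on C1.

Step 14
Reactants: 21 (2S,3S,4E)-2-[(4S)-5-(benzyloxy)-4-methylpentyl]-3-{3,4-bis(benzyloxy)-5-[(benzyloxy)carbonyl]-2-[(2R,3E)-pent-3-en-2-yl]phenyl}hex-4-enoic acid
Product: 23 benzyl 2,3-bis(benzyloxy)-5-{(2S,3S,4E)-2-[(4S)-5-(benzyloxy)-4-methylpentyl]-1-hydroxyhex-4-en-3-yl}-4-[(2R,3E)-pent-3-en-2-yl]benzoate, via mixed anhydride 22 (not isolated)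
Conditions: i-BuOCOCl, N-methylmorpholine, THF, −15 °C; then NaBH4, H2O, 0 °C
Reagents that add atoms: isobutyl chloroformate, CC(C)COC(Cl)=O (held only by intermediate 22)
Why: Mixed-anhydride activation followed by borohydride reduction reduces only the activated carboxyl group; the aryl benzyl ester and both alkenes are inert to NaBH4, which is why borane and LiAlH4 are avoided.

Step 15
Reactants: 23 benzyl 2,3-bis(benzyloxy)-5-{(2S,3S,4E)-2-[(4S)-5-(benzyloxy)-4-methylpentyl]-1-hydroxyhex-4-en-3-yl}-4-[(2R,3E)-pent-3-en-2-yl]benzoate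
Product: 24 benzyl 5-{(2S,3S,4E)-1-acetoxy-2-[(4S)-5-(benzyloxy)-4-methylpentyl]hex-4-en-3-yl}-2,3-bis(benzyloxy)-4-[(2R,3E)-pent-3-en-2-yl]benzoate
Conditions: Ac2O, pyridine, DMAP (cat.), CH2Cl2, rt
Reagents that add atoms: acetic anhydride, CC(=O)OC(C)=O
Why: Acylation of the only free hydroxyl group installs the acetate of the target while every other oxygen is benzyl-protected.

Step 16
Reactants: 24 benzyl 5-{(2S,3S,4E)-1-acetoxy-2-[(4S)-5-(benzyloxy)-4-methylpentyl]hex-4-en-3-yl}-2,3-bis(benzyloxy)-4-[(2R,3E)-pent-3-en-2-yl]benzoate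
Product: 25 benzyl (5R,8S)-8-[(2S,6S)-1-acetoxy-7-(benzyloxy)-6-methylheptan-2-yl]-3,4-bis(benzyloxy)-5-methyl-5,8-dihydronaphthalene-2-carboxylate
Conditions: second-generation Hoveyda–Grubbs catalyst (10 mol%), 1,4-benzoquinone (20 mol%), toluene (0.005 M), 80 °C, argon sparge
Reagents that add atoms: none
Why: Ring-closing olefin metathesis (Chauvin mechanism): the ruthenium alkylidene exchanges with one propenyl group by [2+2] cycloaddition and cycloreversion, the new benzylic-allylic alkylidene adds intramolecularly to the second propenyl group, and collapse of the ruthenacyclobutane forms C2=C3 with overall loss of but-2-ene. The closest known reaction type is the ring-closing metathesis of ortho-diallylarenes to 1,4-dihydronaphthalenes. The six-membered carbocycle is closed by joining the two alkene carbons attached to C1 and C4, and the ring alkene is necessarily cis. No stereocentre is formed: C1, C4, C11 and C15 are set earlier and only the alkene carbons react. The step needs cyclisation over oligomerisation and no migration of the new double bond into conjugation, which would epimerise C1 or C4. The rigid ortho arrangement on the arene holds the two alkenes close, high dilution disfavours cross-metathesis, and benzoquinone should quench ruthenium hydrides.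

Step 17
Reactants: 25 benzyl (5R,8S)-8-[(2S,6S)-1-acetoxy-7-(benzyloxy)-6-methylheptan-2-yl]-3,4-bis(benzyloxy)-5-methyl-5,8-dihydronaphthalene-2-carboxylate
Product: 26 (5R,8S)-8-[(2S,6S)-1-acetoxy-7-hydroxy-6-methylheptan-2-yl]-3,4-dihydroxy-5-methyl-5,6,7,8-tetrahydronaphthalene-2-carboxylic acid
Conditions: H2 (1 atm), Pd(OH)2/C, EtOAc/EtOH, rt
Reagents that add atoms: none
Why: Heterogeneous hydrogenation should saturate the cis ring alkene and hydrogenolyse the two aryl benzyl ethers, the benzyl ester and the alkyl benzyl ether in one operation, while the acetate and the benzylic C–H stereocentres are unaffected.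

Compound list
1 | rac-(E)-pent-3-en-2-ol | C/C=C/C(C)O | starting material
2 | (2R,3E)-pent-3-en-2-yl acetate | C/C=C/[C@@H](C)OC(C)=O | intermediate
3 | (2R,3E)-pent-3-en-2-ol | C/C=C/[C@@H](C)O | intermediate
4 | 5-bromo-2,3-dihydroxybenzoic acid | OC(=O)c1cc(Br)cc(O)c1O | starting material
5 | benzyl 5-bromo-2,3-dihydroxybenzoate | O=C(OCc1ccccc1)c1cc(Br)cc(O)c1O | intermediate
6 | benzyl 5-bromo-2-hydroxy-3-{[(2S,3E)-pent-3-en-2-yl]oxy}benzoate | O=C(OCc1ccccc1)c1cc(Br)cc(O[C@@H](C)/C=C/C)c1O | intermediate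
7 | benzyl 5-bromo-2,3-dihydroxy-4-[(2R,3E)-pent-3-en-2-yl]benzoate | O=C(OCc1ccccc1)c1cc(Br)c([C@H](C)/C=C/C)c(O)c1O | intermediate
8 | benzyl 2,3-bis(benzyloxy)-5-bromo-4-[(2R,3E)-pent-3-en-2-yl]benzoate | O=C(OCc1ccccc1)c1cc(Br)c([C@H](C)/C=C/C)c(OCc2ccccc2)c1OCc1ccccc1 | intermediate
9 | but-3-en-2-one (methyl vinyl ketone) | C=CC(C)=O | starting material
10 | benzyl 2,3-bis(benzyloxy)-5-[(1E)-3-oxobut-1-en-1-yl]-4-[(2R,3E)-pent-3-en-2-yl]benzoate | CC(=O)/C=C/c1cc(C(=O)OCc2ccccc2)c(OCc2ccccc2)c(OCc2ccccc2)c1[C@H](C)/C=C/C | intermediate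
11 | benzyl 2,3-bis(benzyloxy)-5-[(1E,3R)-3-hydroxybut-1-en-1-yl]-4-[(2R,3E)-pent-3-en-2-yl]benzoate | C[C@@H](O)/C=C/c1cc(C(=O)OCc2ccccc2)c(OCc2ccccc2)c(OCc2ccccc2)c1[C@H](C)/C=C/C | intermediate
12 | (2R)-3-bromo-2-methylpropan-1-ol | OC[C@@H](C)CBr | starting material
13 | benzyl (2R)-3-bromo-2-methylpropyl ether | BrC[C@H](C)COCc1ccccc1 | intermediate
14 | ethyl 4-bromobutanoate | CCOC(=O)CCCBr | starting material
15 | [(2R)-3-(benzyloxy)-2-methylpropyl]magnesium bromide | Br[Mg]C[C@H](C)COCc1ccccc1 | intermediate (not isolated)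
16 | ethyl (6S)-7-(benzyloxy)-6-methylheptanoate | CCOC(=O)CCCC[C@H](C)COCc1ccccc1 | intermediate
17 | (6S)-7-(benzyloxy)-6-methylheptanoic acid | OC(=O)CCCC[C@H](C)COCc1ccccc1 | intermediate
18 | benzyl 2,3-bis(benzyloxy)-5-[(1E,3R)-3-{[(6S)-7-(benzyloxy)-6-methylheptanoyl]oxy}but-1-en-1-yl]-4-[(2R,3E)-pent-3-en-2-yl]benzoate | C[C@@H](OC(=O)CCCC[C@H](C)COCc1ccccc1)/C=C/c1cc(C(=O)OCc2ccccc2)c(OCc2ccccc2)c(OCc2ccccc2)c1[C@H](C)/C=C/C | intermediate
19 | (E)-trimethylsilyl ketene acetal of 18 (alkyl chain cis to the allyloxy oxygen, trans to OSiMe3) | C[C@@H](O/C(O[Si](C)(C)C)=C\CCC[C@H](C)COCc1ccccc1)/C=C/c1cc(C(=O)OCc2ccccc2)c(OCc2ccccc2)c(OCc2ccccc2)c1[C@H](C)/C=C/C | intermediate (not isolated)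
20 | trimethylsilyl ester of acid 21 | C[Si](C)(C)OC(=O)[C@@H](CCC[C@H](C)COCc1ccccc1)[C@H](/C=C/C)c1cc(C(=O)OCc2ccccc2)c(OCc2ccccc2)c(OCc2ccccc2)c1[C@H](C)/C=C/C | intermediate (not isolated)
21 | (2S,3S,4E)-2-[(4S)-5-(benzyloxy)-4-methylpentyl]-3-{3,4-bis(benzyloxy)-5-[(benzyloxy)carbonyl]-2-[(2R,3E)-pent-3-en-2-yl]phenyl}hex-4-enoic acid | OC(=O)[C@@H](CCC[C@H](C)COCc1ccccc1)[C@H](/C=C/C)c1cc(C(=O)OCc2ccccc2)c(OCc2ccccc2)c(OCc2ccccc2)c1[C@H](C)/C=C/C | intermediate
22 | isobutyl carbonic mixed anhydride of acid 21 | CC(C)COC(=O)OC(=O)[C@@H](CCC[C@H](C)COCc1ccccc1)[C@H](/C=C/C)c1cc(C(=O)OCc2ccccc2)c(OCc2ccccc2)c(OCc2ccccc2)c1[C@H](C)/C=C/C | intermediate (not isolated)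
23 | benzyl 2,3-bis(benzyloxy)-5-{(2S,3S,4E)-2-[(4S)-5-(benzyloxy)-4-methylpentyl]-1-hydroxyhex-4-en-3-yl}-4-[(2R,3E)-pent-3-en-2-yl]benzoate | OC[C@@H](CCC[C@H](C)COCc1ccccc1)[C@H](/C=C/C)c1cc(C(=O)OCc2ccccc2)c(OCc2ccccc2)c(OCc2ccccc2)c1[C@H](C)/C=C/C | intermediate
24 | benzyl 5-{(2S,3S,4E)-1-acetoxy-2-[(4S)-5-(benzyloxy)-4-methylpentyl]hex-4-en-3-yl}-2,3-bis(benzyloxy)-4-[(2R,3E)-pent-3-en-2-yl]benzoate | CC(=O)OC[C@@H](CCC[C@H](C)COCc1ccccc1)[C@H](/C=C/C)c1cc(C(=O)OCc2ccccc2)c(OCc2ccccc2)c(OCc2ccccc2)c1[C@H](C)/C=C/C | intermediate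
25 | benzyl (5R,8S)-8-[(2S,6S)-1-acetoxy-7-(benzyloxy)-6-methylheptan-2-yl]-3,4-bis(benzyloxy)-5-methyl-5,8-dihydronaphthalene-2-carboxylate | CC(=O)OC[C@@H](CCC[C@H](C)COCc3ccccc3)[C@@H]1C=C[C@@H](C)c2c1cc(C(=O)OCc3ccccc3)c(OCc3ccccc3)c2OCc3ccccc3 | intermediate
26 | (5R,8S)-8-[(2S,6S)-1-acetoxy-7-hydroxy-6-methylheptan-2-yl]-3,4-dihydroxy-5-methyl-5,6,7,8-tetrahydronaphthalene-2-carboxylic acid | CC(=O)OC[C@@H](CCC[C@H](C)CO)[C@@H]1CC[C@@H](C)c2c1cc(C(=O)O)c(O)c2O | target

Total step count: 17. Longest linear sequence: 13 steps (steps 1, 2, 4–8, 12–17).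

Steps most likely to fail

Step 16 (ring-closing metathesis). Initiation at two internal, allylically branched propenyl groups may be slow, so that oligomerisation or ruthenium-hydride migration of a double bond into conjugation (loss of the C1 or C4 configuration) competes with ring closure. The fallback sets out from 24 and forms the same bond by reductive carbonyl coupling instead of metathesis. Oxidative cleavage of both propenyl groups (OsO4 cat., NaIO4, 2,6-lutidine, dioxane/H2O) should give the dialdehyde benzyl 5-[(2S,3S,7S)-3-(acetoxymethyl)-8-(benzyloxy)-7-methyl-1-oxooctan-2-yl]-2,3-bis(benzyloxy)-4-[(2S)-1-oxopropan-2-yl]benzoate F2 (configurations unchanged; descriptors differ by priority only). Intramolecular McMurry coupling (TiCl3(DME)1.5, Zn–Cu, DME, reflux, slow addition) then joins the two aldehyde carbons as C2=C3 and returns to the route at 25.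

Step 7 (Heck reaction). Oxidative addition and insertion at the ortho-branched, electron-rich bromide may be sluggish while 9 polymerises, and palladium hydride may shift the propenyl double bond into conjugation and erase the C4 stereocentre. The fallback sets out from 8 and uses a cross-coupling that passes through no palladium hydride. (R)-But-3-yn-2-ol (commercial, C#C[C@@H](C)O) is hydroborated with pinacolborane (Cp2Zr(H)Cl cat., Et3N cat., CH2Cl2, rt, aqueous work-up) to (2R,3E)-4-(4,4,5,5-tetramethyl-1,3,2-dioxaborolan-2-yl)but-3-en-2-ol F1. Suzuki–Miyaura coupling of F1 with 8 (Pd(OAc)2, SPhos, K3PO4, THF/H2O, 60 °C) should give the (R)-allylic alcohol directly, with its carbinol centre taken from the chiral pool. The fallback returns to the route at 11, so that steps 7 and 8 are both replaced.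

Step 17 (hydrogenation and hydrogenolysis). Reversible palladium-hydride addition may move the ring double bond from C2=C3 to C1=C2 or C3=C4 before it is reduced, which would scramble C1 or C4; cleavage of the alkyl benzyl ether may also lag behind. The fallback sets out from 25 and separates the two tasks. Metal-free diimide reduction (2-nitrobenzenesulfonylhydrazide, Et3N, CH2Cl2, rt; concerted syn transfer of two hydrogens, no isomerisation pathway) should give benzyl (5R,8S)-8-[(2S,6S)-1-acetoxy-7-(benzyloxy)-6-methylheptan-2-yl]-3,4-bis(benzyloxy)-5-methyl-5,6,7,8-tetrahydronaphthalene-2-carboxylate F3. Hydrogenolysis of F3 (H2, Pd/C, EtOAc/EtOH, rt) then removes the four benzyl groups and returns to the route at 26.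

Further compounds
F1 | step 7 | (2R,3E)-4-(4,4,5,5-tetramethyl-1,3,2-dioxaborolan-2-yl)but-3-en-2-ol | C[C@@H](O)/C=C/B1OC(C)(C)C(C)(C)O1
F2 | step 16 | benzyl 5-[(2S,3S,7S)-3-(acetoxymethyl)-8-(benzyloxy)-7-methyl-1-oxooctan-2-yl]-2,3-bis(benzyloxy)-4-[(2S)-1-oxopropan-2-yl]benzoate | CC(=O)OC[C@@H](CCC[C@H](C)COCc1ccccc1)[C@H](C=O)c1cc(C(=O)OCc2ccccc2)c(OCc2ccccc2)c(OCc2ccccc2)c1[C@H](C)C=O
F3 | step 17 | benzyl (5R,8S)-8-[(2S,6S)-1-acetoxy-7-(benzyloxy)-6-methylheptan-2-yl]-3,4-bis(benzyloxy)-5-methyl-5,6,7,8-tetrahydronaphthalene-2-carboxylate | CC(=O)OC[C@@H](CCC[C@H](C)COCc3ccccc3)[C@@H]1CC[C@@H](C)c2c1cc(C(=O)OCc3ccccc3)c(OCc3ccccc3)c2OCc3ccccc3
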